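**Plan**
1. Cuts, in retrosynthetic order: the galloyl ester C–O bond at C3 of the lower unit and all O-benzyl groups; in the upper unit the C2–C1' bond to ring B and the C2–H bond (C2 becomes a lactone carbonyl), then the C3–O bond; the aryl ether bond O1–C8a; last the interflavan bond C4(upper)–C8(lower).
2. Enabling feature: in the upper 7-hydroxyflavan unit O1 is the only atom between C8a of resorcinol ring A and C2 of pyran ring C, and C4 of ring C is a diarylmethine. With O1 taken out, the same carbons form the five-membered ketone of a 3-arylindan-1-one (C8a = C7a, C2 = C1, C4 = C3), so an aryl-migrating Baeyer–Villiger oxidation restores O1–C8a.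
3. Forward: ring A of the upper unit and its five-membered ketone are bought as 6-hydroxyindan-1-one; the lower unit, intact from (−)-epigallocatechin, is joined through C8 by conjugate arylation of the derived indenone; oxygen insertion expands the cyclopentanone to the six-membered lactone (ring C); ring B is added to the lactone carbonyl, the lactol is reduced, and the gallate is attached before global debenzylation.
4. Stereochemistry: lower C2 and C3 come from the chiral pool; upper C4 from the (R)-BINAP/rhodium catalyst in the arylation; upper C3 from enolate hydroxylation anti to the C4 aryl group; upper C2 from axial hydride delivery to the cyclic oxocarbenium ion, cis to the C3 benzyloxy group.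

Key step: step 7

Abbreviations: Bn = benzyl; TBS = tert-butyldimethylsilyl; ArL = (2R,3R)-5,7-bis(benzyloxy)-3-(tert-butyldimethylsilyloxy)-2-[3,4,5-tris(benzyloxy)phenyl]chroman-8-yl, the protected lower unit bound through C8.
Remark (assumption): the facial sense of the rhodium/BINAP arylation of the indenone is taken to follow that established for cyclopent-2-enone, so that (R)-BINAP gives the 3S ketone.
Remark (assumption): the lactol from the aryllithium addition is drawn as the cyclic hemiketal although it may be partly open-chain; both forms converge in the reduction. 3,4,5-Tris(benzyloxy)benzoic acid is taken as commercially available.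

**Step 1**
Reactants: 1 6-hydroxyindan-1-one
Product: 2 6-(benzyloxy)indan-1-one
Conditions: BnBr, K2CO3, acetone, reflux
Reagents that add atoms: benzyl bromide, BrCc1ccccc1
Why: Williamson etherification of the phenol, the only acidic OH group, under conditions too weakly basic to alkylate the ketone α-carbon.

**Step 2**
Reactants: 2 6-(benzyloxy)indan-1-one
Product: 4 6-(benzyloxy)-1H-inden-1-one, via silyl enol ether 3 (not isolated)
Conditions: Me3SiOTf, Et3N, CH2Cl2, 0 °C; then Pd(OAc)2, MeCN, rt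
Reagents that add atoms: none
Why: Saegusa–Ito dehydrogenation, in which the enol silane (possible only toward C2) is palladated by palladium diacetate and loses the C3 hydrogen by β-hydride elimination under neutral conditions that spare the benzyl ether; the indenone should be used at once because it is prone to dimerisation.

**Step 3**
Reactants: 5 (−)-epigallocatechin
Product: 6 (2R,3R)-5,7-bis(benzyloxy)-2-[3,4,5-tris(benzyloxy)phenyl]chroman-3-ol
Conditions: BnBr, K2CO3, DMF, 0 °C to rt, Ar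
Reagents that add atoms: benzyl bromide, BrCc1ccccc1
Why: Williamson O-alkylation in which K2CO3 deprotonates only the five phenols, so the C3 alcohol stays free and both stereocentres should be retained.

**Step 4**
Reactants: 6 (2R,3R)-5,7-bis(benzyloxy)-2-[3,4,5-tris(benzyloxy)phenyl]chroman-3-ol
Product: 7 (2R,3R)-5,7-bis(benzyloxy)-8-bromo-2-[3,4,5-tris(benzyloxy)phenyl]chroman-3-ol
Conditions: NBS (1 equiv), CH2Cl2, −78 °C to rt
Reagents that add atoms: N-bromosuccinimide, O=C1CCC(=O)N1Br
Why: Electrophilic aromatic bromination with one equivalent of NBS at low temperature should go to C8, the most nucleophilic free position of ring A in benzylated flavan-3-ols, and so fixes the site of the later interflavan bond.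

**Step 5**
Reactants: 7 (2R,3R)-5,7-bis(benzyloxy)-8-bromo-2-[3,4,5-tris(benzyloxy)phenyl]chroman-3-ol
Product: 8 ArL–Br [(2R,3R)-5,7-bis(benzyloxy)-8-bromo-3-(tert-butyldimethylsilyloxy)-2-[3,4,5-tris(benzyloxy)phenyl]chromane]
Conditions: TBSCl, imidazole, DMF, rt
Reagents that add atoms: tert-butyldimethylsilyl chloride, CC(C)(C)[Si](C)(C)Cl
Why: Standard silylation of the secondary alcohol masks the only acidic proton before the organometallic steps and marks the lower C3 oxygen for late, selective galloylation.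

**Step 6**
Reactants: 8 ArL–Br; 4 6-(benzyloxy)-1H-inden-1-one
Product: 12 (3S)-6-(benzyloxy)-3-ArL-indan-1-one, via aryllithium 9 (not isolated), via arylzinc chloride 10 (not isolated), via silyl enol ether 11 (not isolated)
Conditions: t-BuLi (2 equiv), THF, −78 °C; ZnCl2, −78 to 0 °C; 4, [RhCl((R)-BINAP)]2 (3 mol %), Me3SiCl, THF, 20 °C; 1 M HCl (aq.), 0 °C
Reagents that add atoms: none
Why: Bromine–lithium exchange and transmetalation give an arylzinc chloride that passes its aryl group to rhodium, and the aryl–rhodium species should add in Hayashi–Miyaura 1,4-fashion to the unhindered β-carbon of the strained enone while Me3SiCl traps the enolate; the new diarylmethine centre (3S) is set by the (R)-BINAP ligand, the remote stereocentres of the nucleophile being expected to matter little.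

**Step 7**
Reactants: 12 (3S)-6-(benzyloxy)-3-ArL-indan-1-one
Product: 13 (4S)-7-(benzyloxy)-4-ArL-chroman-2-one
Conditions: mCPBA, NaHCO3, CH2Cl2, 0 °C to rt, dark
Reagents that add atoms: 3-chloroperoxybenzoic acid, O=C(OO)c1cccc(Cl)c1
Why: The peroxy acid adds to the strained five-ring ketone to give the Criegee tetrahedral adduct, from which the arene carbon C7a migrates to the proximal peroxide oxygen with loss of 3-chlorobenzoate, so that oxygen ends up between C1 and C7a. The closest known reaction is the Baeyer–Villiger oxidation of 1-indanones, 3-aryl-1-indanones included, to 3,4-dihydrocoumarins. The six-membered lactone is closed by ring expansion through this 1,2-aryl shift (insertion of oxygen into the C1–C7a bond of the cyclopentanone) and not by a cyclisation, and the bond made is O1–C8a of the future flavan. No stereocentre is formed: the diarylmethine carbon neither migrates nor enolises and should become C4 of the lactone with unchanged configuration. Regioselectivity (aryl over methylene migration) rests on the higher migratory aptitude of the sp2 carbon, which carries the developing positive charge better than a primary alkyl group. Chemoselectivity (ketone before the electron-rich benzyloxyarenes) rests on the bicarbonate buffer, which removes the carboxylic acid that catalyses electrophilic arene hydroxylation, on the two benzyloxy groups flanking the only free position of the lower ring A, and on the ketone not being deactivated by the 6-benzyloxy donor, which is meta to C7a.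

**Step 8**
Reactants: 13 (4S)-7-(benzyloxy)-4-ArL-chroman-2-one
Product: 15 (3S,4S)-7-(benzyloxy)-3-hydroxy-4-ArL-chroman-2-one, via sodium enolate 14 (not isolated)
Conditions: NaN(SiMe3)2, THF, −78 °C; 2-(phenylsulfonyl)-3-phenyloxaziridine, −78 °C; sat. aq. NH4Cl
Reagents that add atoms: 2-(phenylsulfonyl)-3-phenyloxaziridine, O=S(=O)(c1ccccc1)N1OC1c1ccccc1
Why: Davis oxidation of the lactone enolate, in which the bulky pseudo-axial C4 aryl group shields one face so that oxygen should be delivered anti to it, setting C3 (S) trans to C4.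

**Step 9**
Reactants: 15 (3S,4S)-7-(benzyloxy)-3-hydroxy-4-ArL-chroman-2-one
Product: 16 (3S,4S)-3,7-bis(benzyloxy)-4-ArL-chroman-2-one
Conditions: BnBr, Ag2O, 4 Å MS, CH2Cl2, rt, dark
Reagents that add atoms: benzyl bromide, BrCc1ccccc1
Why: Silver oxide-promoted O-benzylation (a Williamson-type alkylation under essentially neutral conditions) caps the α-hydroxy lactone without the strong base that would epimerise C3 or open the aryl ester.

**Step 10**
Reactants: 17 5-bromo-1,2,3-trimethoxybenzene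
Product: 18 5-bromobenzene-1,2,3-triol
Conditions: BBr3, CH2Cl2, −78 °C to rt; H2O
Reagents that add atoms: none
Why: Lewis-acid cleavage of the three aryl methyl ethers by BBr3, to which the aryl bromide is inert, exposes the pyrogallol for re-protection with a hydrogenolysable group.

**Step 11**
Reactants: 18 5-bromobenzene-1,2,3-triol
Product: 19 5-bromo-1,2,3-tris(benzyloxy)benzene
Conditions: BnBr, K2CO3, DMF, rt, Ar
Reagents that add atoms: benzyl bromide, BrCc1ccccc1
Why: Williamson etherification of the three phenols under argon gives the ring B bromide in the same protecting-group pattern as the rest of the molecule.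

**Step 12**
Reactants: 19 5-bromo-1,2,3-tris(benzyloxy)benzene; 16 (3S,4S)-3,7-bis(benzyloxy)-4-ArL-chroman-2-one
Product: 21 (3S,4S)-3,7-bis(benzyloxy)-4-ArL-2-[3,4,5-tris(benzyloxy)phenyl]chroman-2-ol (mixture of C2 epimers), via aryllithium 20 (not isolated)
Conditions: 19, n-BuLi, THF, −78 °C; then 16, THF, −78 °C; sat. aq. NH4Cl, −78 °C
Reagents that add atoms: none
Why: Bromine–lithium exchange gives the ring B aryllithium, which should add once to the lactone carbonyl at −78 °C because the lithium alkoxide of the tetrahedral adduct is held by chelation to the neighbouring benzyloxy oxygen until the cold quench, as in aryllithium additions to benzyl-protected aldonolactones.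

**Step 13**
Reactants: 21 (3S,4S)-3,7-bis(benzyloxy)-4-ArL-2-[3,4,5-tris(benzyloxy)phenyl]chroman-2-ol
Product: 22 (2R,3S,4S)-3,7-bis(benzyloxy)-4-ArL-2-[3,4,5-tris(benzyloxy)phenyl]chromane
Conditions: Et3SiH, BF3·OEt2, CH2Cl2/MeCN, −40 to −20 °C
Reagents that add atoms: none
Why: Ionic (silane) reduction of the hemiketal through the cyclic 2-aryl oxocarbenium ion, in which hydride should attack axially on the half-chair that carries the 3-benzyloxy and 4-aryl groups pseudo-equatorially, placing the ring B aryl group equatorial and trans to C3–O (2R), the same course as the reduction of 2-O-benzyl lactols to β-C-aryl glycosides.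

**Step 14**
Reactants: 22 (2R,3S,4S)-3,7-bis(benzyloxy)-4-ArL-2-[3,4,5-tris(benzyloxy)phenyl]chromane
Product: 23 (2R,3R)-5,7-bis(benzyloxy)-8-[(2R,3S,4S)-3,7-bis(benzyloxy)-2-(3,4,5-tris(benzyloxy)phenyl)chroman-4-yl]-2-[3,4,5-tris(benzyloxy)phenyl]chroman-3-ol
Conditions: Bu4NF, THF, 0 °C to rt
Reagents that add atoms: none
Why: Fluoride-induced cleavage of the silyl ether frees only the lower C3 hydroxyl, since every other oxygen is a benzyl ether, and any silyl ether already lost to BF3·OEt2 in step 13 would converge on the same alcohol.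

**Step 15**
Reactants: 23 the lower C3 alcohol; 24 3,4,5-tris(benzyloxy)benzoic acid
Product: 25 3-O-[3,4,5-tris(benzyloxy)benzoyl] ester of 23 (trideca-O-benzyl derivative of the target)
Conditions: DCC, DMAP, CH2Cl2, rt
Reagents that add atoms: none
Why: Steglich esterification with DMAP as acyl-transfer catalyst should acylate the single free, axial secondary alcohol without touching any stereocentre.

**Step 16**
Reactants: 25 trideca-O-benzyl derivative of the target
Product: 26 robinetinidol-(4α→8)-epigallocatechin 3-O-gallate (CNP0269431.1)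
Conditions: H2 (1 atm), Pd(OH)2/C, THF/MeOH, rt
Reagents that add atoms: none
Why: Hydrogenolysis over Pd(OH)2/C under neutral conditions should remove all thirteen benzyl ethers while the gallate ester, the interflavan C–C bond and the five stereocentres survive, as in the deprotection of benzylated proanthocyanidin gallates.

**Compound list**
1 | 6-hydroxyindan-1-one | O=C1CCc2ccc(O)cc12 | starting material
2 | 6-(benzyloxy)indan-1-one | O=C1CCc2ccc(OCc3ccccc3)cc12 | intermediate
3 | 5-(benzyloxy)-3-(trimethylsilyloxy)-1H-indene (silyl enol ether of 2) | C[Si](C)(C)OC1=CCc2ccc(OCc3ccccc3)cc12 | intermediate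
4 | 6-(benzyloxy)-1H-inden-1-one | O=C1C=Cc2ccc(OCc3ccccc3)cc12 | intermediate
5 | (−)-epigallocatechin, (2R,3R)-2-(3,4,5-trihydroxyphenyl)chroman-3,5,7-triol | O[C@@H]1Cc2c(O)cc(O)cc2O[C@@H]1c1cc(O)c(O)c(O)c1 | starting material
6 | (2R,3R)-5,7-bis(benzyloxy)-2-[3,4,5-tris(benzyloxy)phenyl]chroman-3-ol | O[C@@H]1Cc2c(OCc5ccccc5)cc(OCc5ccccc5)cc2O[C@@H]1c1cc(OCc5ccccc5)c(OCc5ccccc5)c(OCc5ccccc5)c1 | intermediate
7 | (2R,3R)-5,7-bis(benzyloxy)-8-bromo-2-[3,4,5-tris(benzyloxy)phenyl]chroman-3-ol | O[C@@H]1Cc2c(OCc5ccccc5)cc(OCc5ccccc5)c(Br)c2O[C@@H]1c1cc(OCc5ccccc5)c(OCc5ccccc5)c(OCc5ccccc5)c1 | intermediate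
8 | ArL–Br, (2R,3R)-5,7-bis(benzyloxy)-8-bromo-3-(tert-butyldimethylsilyloxy)-2-[3,4,5-tris(benzyloxy)phenyl]chromane | CC(C)(C)[Si](C)(C)O[C@@H]1Cc2c(OCc5ccccc5)cc(OCc5ccccc5)c(Br)c2O[C@@H]1c1cc(OCc5ccccc5)c(OCc5ccccc5)c(OCc5ccccc5)c1 | intermediate
9 | ArL–Li (8-lithio compound from 8) | CC(C)(C)[Si](C)(C)O[C@@H]1Cc2c(OCc5ccccc5)cc(OCc5ccccc5)c([Li])c2O[C@@H]1c1cc(OCc5ccccc5)c(OCc5ccccc5)c(OCc5ccccc5)c1 | intermediate
10 | ArL–ZnCl (8-chlorozincio compound) | CC(C)(C)[Si](C)(C)O[C@@H]1Cc2c(OCc5ccccc5)cc(OCc5ccccc5)c([Zn]Cl)c2O[C@@H]1c1cc(OCc5ccccc5)c(OCc5ccccc5)c(OCc5ccccc5)c1 | intermediate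
11 | (1S)-5-(benzyloxy)-1-ArL-3-(trimethylsilyloxy)-1H-indene (silyl enol ether of 12) | CC(C)(C)[Si](C)(C)O[C@@H]1Cc2c(OCc5ccccc5)cc(OCc5ccccc5)c([C@@H]3c4ccc(OCc5ccccc5)cc4C(O[Si](C)(C)C)=C3)c2O[C@@H]1c1cc(OCc5ccccc5)c(OCc5ccccc5)c(OCc5ccccc5)c1 | intermediate
12 | (3S)-6-(benzyloxy)-3-ArL-indan-1-one | CC(C)(C)[Si](C)(C)O[C@@H]1Cc2c(OCc5ccccc5)cc(OCc5ccccc5)c([C@@H]3c4ccc(OCc5ccccc5)cc4C(=O)C3)c2O[C@@H]1c1cc(OCc5ccccc5)c(OCc5ccccc5)c(OCc5ccccc5)c1 | intermediate
13 | (4S)-7-(benzyloxy)-4-ArL-chroman-2-one (3,4-dihydrocoumarin) | CC(C)(C)[Si](C)(C)O[C@@H]1Cc2c(OCc5ccccc5)cc(OCc5ccccc5)c([C@@H]3c4ccc(OCc5ccccc5)cc4OC(=O)C3)c2O[C@@H]1c1cc(OCc5ccccc5)c(OCc5ccccc5)c(OCc5ccccc5)c1 | intermediate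
14 | sodium enolate of 13 | CC(C)(C)[Si](C)(C)O[C@@H]1Cc2c(OCc5ccccc5)cc(OCc5ccccc5)c([C@@H]3c4ccc(OCc5ccccc5)cc4OC([O-])=C3)c2O[C@@H]1c1cc(OCc5ccccc5)c(OCc5ccccc5)c(OCc5ccccc5)c1.[Na+] | intermediate
15 | (3S,4S)-7-(benzyloxy)-3-hydroxy-4-ArL-chroman-2-one (3,4-trans) | CC(C)(C)[Si](C)(C)O[C@@H]1Cc2c(OCc5ccccc5)cc(OCc5ccccc5)c([C@@H]3c4ccc(OCc5ccccc5)cc4OC(=O)[C@H]3O)c2O[C@@H]1c1cc(OCc5ccccc5)c(OCc5ccccc5)c(OCc5ccccc5)c1 | intermediate
16 | (3S,4S)-3,7-bis(benzyloxy)-4-ArL-chroman-2-one | CC(C)(C)[Si](C)(C)O[C@@H]1Cc2c(OCc5ccccc5)cc(OCc5ccccc5)c([C@@H]3c4ccc(OCc5ccccc5)cc4OC(=O)[C@H]3OCc5ccccc5)c2O[C@@H]1c1cc(OCc5ccccc5)c(OCc5ccccc5)c(OCc5ccccc5)c1 | intermediate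
17 | 5-bromo-1,2,3-trimethoxybenzene | COc1cc(Br)cc(OC)c1OC | starting material
18 | 5-bromobenzene-1,2,3-triol | Oc1cc(Br)cc(O)c1O | intermediate
19 | 5-bromo-1,2,3-tris(benzyloxy)benzene | Brc1cc(OCc2ccccc2)c(OCc2ccccc2)c(OCc2ccccc2)c1 | intermediate
20 | 3,4,5-tris(benzyloxy)phenyllithium | [Li]c1cc(OCc2ccccc2)c(OCc2ccccc2)c(OCc2ccccc2)c1 | intermediate
21 | (3S,4S)-3,7-bis(benzyloxy)-4-ArL-2-[3,4,5-tris(benzyloxy)phenyl]chroman-2-ol (lactol, C2 epimers) | CC(C)(C)[Si](C)(C)O[C@@H]1Cc2c(OCc5ccccc5)cc(OCc5ccccc5)c([C@@H]3c4ccc(OCc5ccccc5)cc4OC(O)(c4cc(OCc5ccccc5)c(OCc5ccccc5)c(OCc5ccccc5)c4)[C@H]3OCc5ccccc5)c2O[C@@H]1c1cc(OCc5ccccc5)c(OCc5ccccc5)c(OCc5ccccc5)c1 | intermediate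
22 | (2R,3S,4S)-3,7-bis(benzyloxy)-4-ArL-2-[3,4,5-tris(benzyloxy)phenyl]chromane | CC(C)(C)[Si](C)(C)O[C@@H]1Cc2c(OCc5ccccc5)cc(OCc5ccccc5)c([C@@H]3c4ccc(OCc5ccccc5)cc4O[C@H](c4cc(OCc5ccccc5)c(OCc5ccccc5)c(OCc5ccccc5)c4)[C@H]3OCc5ccccc5)c2O[C@@H]1c1cc(OCc5ccccc5)c(OCc5ccccc5)c(OCc5ccccc5)c1 | intermediate
23 | (2R,3R)-5,7-bis(benzyloxy)-8-[(2R,3S,4S)-3,7-bis(benzyloxy)-2-(3,4,5-tris(benzyloxy)phenyl)chroman-4-yl]-2-[3,4,5-tris(benzyloxy)phenyl]chroman-3-ol | O[C@@H]1Cc2c(OCc5ccccc5)cc(OCc5ccccc5)c([C@@H]3c4ccc(OCc5ccccc5)cc4O[C@H](c4cc(OCc5ccccc5)c(OCc5ccccc5)c(OCc5ccccc5)c4)[C@H]3OCc5ccccc5)c2O[C@@H]1c1cc(OCc5ccccc5)c(OCc5ccccc5)c(OCc5ccccc5)c1 | intermediate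
24 | 3,4,5-tris(benzyloxy)benzoic acid | OC(=O)c1cc(OCc2ccccc2)c(OCc2ccccc2)c(OCc2ccccc2)c1 | starting material
25 | 3-O-[3,4,5-tris(benzyloxy)benzoyl] ester of 23 (trideca-O-benzyl target) | O=C(O[C@@H]1Cc2c(OCc5ccccc5)cc(OCc5ccccc5)c([C@@H]3c4ccc(OCc5ccccc5)cc4O[C@H](c4cc(OCc5ccccc5)c(OCc5ccccc5)c(OCc5ccccc5)c4)[C@H]3OCc5ccccc5)c2O[C@@H]1c1cc(OCc5ccccc5)c(OCc5ccccc5)c(OCc5ccccc5)c1)c1cc(OCc5ccccc5)c(OCc5ccccc5)c(OCc5ccccc5)c1 | intermediate
26 | robinetinidol-(4α→8)-epigallocatechin 3-O-gallate, [(2R,3R)-8-[(2R,3S,4S)-3,7-dihydroxy-2-(3,4,5-trihydroxyphenyl)chroman-4-yl]-5,7-dihydroxy-2-(3,4,5-trihydroxyphenyl)chroman-3-yl] 3,4,5-trihydroxybenzoate | O=C(O[C@@H]1Cc2c(O)cc(O)c([C@@H]3c4ccc(O)cc4O[C@H](c4cc(O)c(O)c(O)c4)[C@H]3O)c2O[C@@H]1c1cc(O)c(O)c(O)c1)c1cc(O)c(O)c(O)c1 | target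

**Totals**
Total step count: 16. Longest linear sequence: 12 steps (from 5 through steps 3–9 and 12–16 to 26).

**Steps most likely to fail**

Step 6. The di-ortho-oxygenated aryl group may transfer to rhodium and insert into the enone too slowly, so that the indenone dimerises first. The chiral nucleophile may also erode the facial selectivity imposed by the ligand. The fallback sets out from 8 and comes back at 12, and forms the C3–C3a bond intramolecularly with the hindered aryl group already in place. Bromide 8 is lithiated (t-BuLi, THF, −78 °C) and formylated with DMF to give the 8-carbaldehyde F1. Claisen–Schmidt condensation (KOH, EtOH/THF) with commercially available 1-[5-(benzyloxy)-2-hydroxyphenyl]ethanone should give the (E)-2'-hydroxychalcone F2, which Tf2O/pyridine converts into the aryl triflate F3. An asymmetric intramolecular reductive Heck cyclisation then closes the five-membered ketone and returns to indanone 12. Its conditions are Pd(OAc)2, the enantiomer of the 3,5-Xyl-MeO-BIPHEP ligand that gives the 3S centre, 1,8-bis(dimethylamino)naphthalene, DMF, heat.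

Step 7. Electrophilic hydroxylation of the lower ring A at its free C6 position, followed by oxidation to a quinone, may outpace the slow oxygen insertion into an aryl ketone under buffered conditions. The fallback sets out from 12 and comes back at 13, and keeps the same oxygen insertion but blocks the vulnerable position first. NBS (CH2Cl2, −78 °C) should brominate C6 of the lower ring A of 12 to give the bromo ketone F4. With that ring fully substituted and deactivated, the peracid oxidation can be driven with excess mCPBA and longer time to the bromo lactone F5. Radical hydrodebromination (Bu3SnH, AIBN, toluene, 80 °C) then returns to lactone 13.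

Step 12. The tetrahedral lithium adduct may collapse by loss of the phenoxide to the aryl ketone, which then takes up a second aryllithium; alternatively the aryllithium may enolise the lactone instead of adding. The fallback sets out from 16 and comes back at 21. The lactone is opened with MeNH(OMe)·HCl and i-PrMgCl (THF, −20 °C) to the phenolic Weinreb amide F6. Two equivalents of aryllithium 20, the first consumed by the phenol, then add once through the stable chelated adduct, which releases the ketone only on work-up. The product is the keto phenol F7, the open-chain tautomer of lactol 21, with which the route is rejoined at 21 before the silane reduction.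

**Further compounds**
F1 | step 6 | ArL–CHO, (2R,3R)-5,7-bis(benzyloxy)-3-(tert-butyldimethylsilyloxy)-2-[3,4,5-tris(benzyloxy)phenyl]chromane-8-carbaldehyde | CC(C)(C)[Si](C)(C)O[C@@H]1Cc2c(OCc5ccccc5)cc(OCc5ccccc5)c(C=O)c2O[C@@H]1c1cc(OCc5ccccc5)c(OCc5ccccc5)c(OCc5ccccc5)c1
F2 | step 6 | (E)-1-[5-(benzyloxy)-2-hydroxyphenyl]-3-ArL-prop-2-en-1-one | CC(C)(C)[Si](C)(C)O[C@@H]1Cc2c(OCc5ccccc5)cc(OCc5ccccc5)c(/C=C/C(=O)c3cc(OCc5ccccc5)ccc3O)c2O[C@@H]1c1cc(OCc5ccccc5)c(OCc5ccccc5)c(OCc5ccccc5)c1
F3 | step 6 | 4-(benzyloxy)-2-[(E)-3-ArL-prop-2-enoyl]phenyl trifluoromethanesulfonate | CC(C)(C)[Si](C)(C)O[C@@H]1Cc2c(OCc5ccccc5)cc(OCc5ccccc5)c(/C=C/C(=O)c3cc(OCc5ccccc5)ccc3OS(=O)(=O)C(F)(F)F)c2O[C@@H]1c1cc(OCc5ccccc5)c(OCc5ccccc5)c(OCc5ccccc5)c1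
F4 | step 7 | 6-bromo derivative of 12 (bromine at C6 of the lower ring A) | CC(C)(C)[Si](C)(C)O[C@@H]1Cc2c(OCc5ccccc5)c(Br)c(OCc5ccccc5)c([C@@H]3c4ccc(OCc5ccccc5)cc4C(=O)C3)c2O[C@@H]1c1cc(OCc5ccccc5)c(OCc5ccccc5)c(OCc5ccccc5)c1
F5 | step 7 | 6-bromo derivative of 13 (bromine at C6 of the lower ring A) | CC(C)(C)[Si](C)(C)O[C@@H]1Cc2c(OCc5ccccc5)c(Br)c(OCc5ccccc5)c([C@@H]3c4ccc(OCc5ccccc5)cc4OC(=O)C3)c2O[C@@H]1c1cc(OCc5ccccc5)c(OCc5ccccc5)c(OCc5ccccc5)c1
F6 | step 12 | (2S,3S)-2-(benzyloxy)-3-[4-(benzyloxy)-2-hydroxyphenyl]-N-methoxy-N-methyl-3-ArL-propanamide | CC(C)(C)[Si](C)(C)O[C@@H]1Cc2c(OCc5ccccc5)cc(OCc5ccccc5)c([C@H](c4ccc(OCc5ccccc5)cc4O)[C@H](OCc5ccccc5)C(=O)N(C)OC)c2O[C@@H]1c1cc(OCc5ccccc5)c(OCc5ccccc5)c(OCc5ccccc5)c1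
F7 | step 12 | (2S,3S)-2-(benzyloxy)-3-[4-(benzyloxy)-2-hydroxyphenyl]-3-ArL-1-[3,4,5-tris(benzyloxy)phenyl]propan-1-one (open-chain tautomer of 21) | CC(C)(C)[Si](C)(C)O[C@@H]1Cc2c(OCc5ccccc5)cc(OCc5ccccc5)c([C@H](c4ccc(OCc5ccccc5)cc4O)[C@H](OCc5ccccc5)C(=O)c4cc(OCc5ccccc5)c(OCc5ccccc5)c(OCc5ccccc5)c4)c2O[C@@H]1c1cc(OCc5ccccc5)c(OCc5ccccc5)c(OCc5ccccc5)c1
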